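**Retrosynthetic overview**
1. Target 17 comes from carbinol 16 by a last-step oxidation, so the two doubly activated CH(Me) centres exist only in the final compound.
2. 16 is cut at C3–C4 into aldehyde 14 and racemic lateral bromide 13; the bond is made by a visible-light photoredox/titanocene radical–polar coupling, with C4 set by the C2 centre.
3. 14 comes from alcohol 10, whose 6-pentyl pyranone is built on the ester carbon of (S)-Roche ester by two Claisen acylations (pentan-3-one, then methyl hexanoate) and cyclodehydration.
4. Ring order: ring B (6-ethyl pyranone) is bought ready-made in 11; ring A (6-pentyl pyranone) is closed in step 4; no other ring is formed.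

Assumption: 2,6-diethyl-3,5-dimethyl-4H-pyran-4-one (11) is taken as a purchasable catalogue compound.

**Step 1**
Reactants: 1 methyl (S)-3-hydroxy-2-methylpropanoate
Product: 2 methyl (S)-3-[(tert-butyldimethylsilyl)oxy]-2-methylpropanoate
Conditions: TBSCl, imidazole, CH2Cl2, 0 °C to rt
Reagents that add atoms: tert-butyldimethylsilyl chloride, CC(C)(C)[Si](C)(C)Cl
Why: Standard imidazole-promoted O-silylation of a primary alcohol, which leaves the bought stereocentre untouched.

**Step 2**
Reactants: 2 methyl (S)-3-[(tert-butyldimethylsilyl)oxy]-2-methylpropanoate; 3 pentan-3-one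
Product: 5 (6S)-7-[(tert-butyldimethylsilyl)oxy]-4,6-dimethylheptane-3,5-dione (C4 epimers and enol forms), via lithium pent-2-en-3-olate 4 (not isolated)
Conditions: 3 (2.5 equiv), LiN(i-Pr)2 (2.5 equiv), THF, −78 °C; then 2, −78 to −20 °C; AcOH quench
Reagents that add atoms: none
Why: Crossed Claisen condensation in which the excess ketone enolate attacks the ester and the product is drained as its lithium diketonate, so the C6–H of the Roche centre is not enolised.

**Step 3**
Reactants: 5 (6S)-7-[(tert-butyldimethylsilyl)oxy]-4,6-dimethylheptane-3,5-dione; 6 methyl hexanoate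
Product: 8 (2S)-1-[(tert-butyldimethylsilyl)oxy]-2,4,6-trimethyldodecane-3,5,7-trione (C4/C6 epimers and enol forms), via dilithium dienediolate 7 (not isolated)
Conditions: LiN(i-Pr)2 (2.3 equiv), THF, −78 to 0 °C; then 6 (1.3 equiv), −78 to 0 °C; AcOH quench
Reagents that add atoms: none
Why: Terminal acylation of a β-diketone dianion (Claisen condensation), where the second deprotonation goes kinetically to the unbranched ethyl CH2 rather than the hindered tertiary C–H of the stereocentre, and the new CH(Me) centres later become sp2.

**Step 4**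
Reactants: 8 (2S)-1-[(tert-butyldimethylsilyl)oxy]-2,4,6-trimethyldodecane-3,5,7-trione
Product: 10 2-[(2S)-1-hydroxypropan-2-yl]-3,5-dimethyl-6-pentyl-4H-pyran-4-one, via silyl ether 9 (not isolated)
Conditions: PPh3, CCl4, THF, rt; then HF·pyridine added to the same flask, 0 °C to rt; NaHCO3 work-up
Reagents that add atoms: none
Why: Cyclodehydration of a 1,3,5-triketone to the 4-pyranone with the neutral PPh3/CCl4 system avoids enolising the adjacent stereocentre, and HF·pyridine then cleaves the primary silyl ether only after the ring is closed.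

**Step 5**
Reactants: 11 2,6-diethyl-3,5-dimethyl-4H-pyran-4-one
Product: 13 2-(1-bromoethyl)-6-ethyl-3,5-dimethyl-4H-pyran-4-one (racemic), via lithium pyran-4-olate 12 (not isolated)
Conditions: LiN(SiMe3)2, THF, −78 °C; cannulated into BrCl2CCCl2Br, THF, −78 °C
Reagents that add atoms: 1,2-dibromo-1,1,2,2-tetrachloroethane, BrC(Cl)(Cl)C(Cl)(Cl)Br
Why: Lateral (vinylogous) deprotonation of a 2-ethyl-4-pyranone followed by electrophilic bromination of the extended enolate at its exocyclic carbon; 11 is symmetric so there is no regiochemical issue, and the racemic centre of 13 is erased in step 7.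

**Step 6**
Reactants: 10 2-[(2S)-1-hydroxypropan-2-yl]-3,5-dimethyl-6-pentyl-4H-pyran-4-one
Product: 14 (2R)-2-(3,5-dimethyl-4-oxo-6-pentyl-4H-pyran-2-yl)propanal
Conditions: Dess–Martin periodinane, pyridine, CH2Cl2, 0 °C; filtered and used crude at once
Reagents that add atoms: none
Why: Dess–Martin oxidation under pyridine buffering is non-enolising, and the configurationally labile α-pyranonyl aldehyde is neither stored nor chromatographed (the descriptor changes from S to R only through CIP priorities).

**Step 7**
Reactants: 14 (2R)-2-(3,5-dimethyl-4-oxo-6-pentyl-4H-pyran-2-yl)propanal; 13 2-(1-bromoethyl)-6-ethyl-3,5-dimethyl-4H-pyran-4-one (1.5 equiv)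
Product: 16 2-[(2S,3R,4R)-4-(6-ethyl-3,5-dimethyl-4-oxo-4H-pyran-2-yl)-3-hydroxypentan-2-yl]-3,5-dimethyl-6-pentyl-4H-pyran-4-one, via titanium pyran-4-olate 15 (not isolated)
Conditions: (C5H5)2TiCl2 (10 mol%), 4CzIPN (3 mol%), Hantzsch ester (1.5 equiv), THF, blue LEDs (456 nm), 10 °C; NaHCO3 work-up
Reagents that add atoms: none
Why: Proposed new method: a photoredox/titanocene dual-catalytic vinylogous Reformatsky (Barbier-type) coupling in which photoreduced trivalent titanium abstracts bromine from the allylic-type bromide 13 (both enantiomers give the same planar radical), a second trivalent titanium traps the radical on oxygen as the tetravalent titanium dienolate 15, and 15 adds through its exocyclic carbon, re-aromatising the pyranone, to aldehyde 14 in an open antiperiplanar transition state without base, so that the C2 centre directs the new centres by Felkin–Anh attack anti to the pyranone ring (C2,C3-syn) combined with the syn preference of the open transition state (C3,C4-syn) to give the all-syn triad (the C3 epimer with the same C2/C4 relation would serve equally, and the C4 epimers are removed by chromatography here); the closest known reactions are the photoredox titanocene-catalysed Barbier allylation of aldehydes and the stoichiometric trivalent-titanium Reformatsky reaction, neither shown for a 4-pyranone lateral bromide or a γ-selective vinylogous case.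

**Step 8**
Reactants: 16 2-[(2S,3R,4R)-4-(6-ethyl-3,5-dimethyl-4-oxo-4H-pyran-2-yl)-3-hydroxypentan-2-yl]-3,5-dimethyl-6-pentyl-4H-pyran-4-one
Product: 17 (2R,4S)-2-(3,5-dimethyl-4-oxo-6-pentyl-4H-pyran-2-yl)-4-(6-ethyl-3,5-dimethyl-4-oxo-4H-pyran-2-yl)pentan-3-one
Conditions: Dess–Martin periodinane, pyridine, CH2Cl2, 0 °C to rt; rapid filtration through buffered silica
Reagents that add atoms: none
Why: Dess–Martin oxidation of the hindered secondary alcohol under buffered neutral conditions creates the ketone last, so the two epimerisable α-centres never meet acid or base (descriptors change to 2R,4S only through CIP priorities).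

**Compound list**
1 | methyl (S)-3-hydroxy-2-methylpropanoate ((S)-Roche ester) | COC(=O)[C@@H](C)CO | starting material
2 | methyl (S)-3-[(tert-butyldimethylsilyl)oxy]-2-methylpropanoate | COC(=O)[C@@H](C)CO[Si](C)(C)C(C)(C)C | intermediate
3 | pentan-3-one | CCC(=O)CC | starting material
4 | lithium pent-2-en-3-olate | [Li+].CC=C([O-])CC | intermediate
5 | (6S)-7-[(tert-butyldimethylsilyl)oxy]-4,6-dimethylheptane-3,5-dione | CCC(=O)C(C)C(=O)[C@@H](C)CO[Si](C)(C)C(C)(C)C | intermediate
6 | methyl hexanoate | CCCCCC(=O)OC | starting material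
7 | dilithium (6S)-7-[(tert-butyldimethylsilyl)oxy]-4,6-dimethylhepta-2,4-diene-3,5-diolate | [Li+].[Li+].CC=C([O-])C(C)=C([O-])[C@@H](C)CO[Si](C)(C)C(C)(C)C | intermediate
8 | (2S)-1-[(tert-butyldimethylsilyl)oxy]-2,4,6-trimethyldodecane-3,5,7-trione | CCCCCC(=O)C(C)C(=O)C(C)C(=O)[C@@H](C)CO[Si](C)(C)C(C)(C)C | intermediate
9 | 2-[(2S)-1-[(tert-butyldimethylsilyl)oxy]propan-2-yl]-3,5-dimethyl-6-pentyl-4H-pyran-4-one | CCCCCc1oc([C@@H](C)CO[Si](C)(C)C(C)(C)C)c(C)c(=O)c1C | intermediate
10 | 2-[(2S)-1-hydroxypropan-2-yl]-3,5-dimethyl-6-pentyl-4H-pyran-4-one | CCCCCc1oc([C@@H](C)CO)c(C)c(=O)c1C | intermediate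
11 | 2,6-diethyl-3,5-dimethyl-4H-pyran-4-one | CCc1oc(CC)c(C)c(=O)c1C | starting material
12 | lithium 6-ethyl-2-ethylidene-3,5-dimethyl-2H-pyran-4-olate | [Li+].CC=C1OC(CC)=C(C)C([O-])=C1C | intermediate
13 | 2-(1-bromoethyl)-6-ethyl-3,5-dimethyl-4H-pyran-4-one (racemic) | CCc1oc(C(C)Br)c(C)c(=O)c1C | intermediate
14 | (2R)-2-(3,5-dimethyl-4-oxo-6-pentyl-4H-pyran-2-yl)propanal | CCCCCc1oc([C@@H](C)C=O)c(C)c(=O)c1C | intermediate
15 | chloridobis(cyclopentadienyl)titanium 6-ethyl-2-ethylidene-3,5-dimethyl-2H-pyran-4-olate, (C5H5)2TiCl(OR), cyclopentadienyl rings drawn sigma-bonded in the SMILES | CC=C1OC(CC)=C(C)C(O[Ti](Cl)(C2C=CC=C2)C3C=CC=C3)=C1C | intermediate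
16 | 2-[(2S,3R,4R)-4-(6-ethyl-3,5-dimethyl-4-oxo-4H-pyran-2-yl)-3-hydroxypentan-2-yl]-3,5-dimethyl-6-pentyl-4H-pyran-4-one | CCCCCc1oc([C@@H](C)[C@H](O)[C@@H](C)c2oc(CC)c(C)c(=O)c2C)c(C)c(=O)c1C | intermediate
17 | (2R,4S)-2-(3,5-dimethyl-4-oxo-6-pentyl-4H-pyran-2-yl)-4-(6-ethyl-3,5-dimethyl-4-oxo-4H-pyran-2-yl)pentan-3-one | CCCCCc1oc([C@@H](C)C(=O)[C@@H](C)c2oc(CC)c(C)c(=O)c2C)c(C)c(=O)c1C | target

**Step count**
Total steps: 8. Longest linear sequence: 7 (steps 1, 2, 3, 4, 6, 7, 8); step 5 is the convergent branch.

**Three steps most likely to fail**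

Step 7 (the proposed new coupling). The risks are weak simple diastereoselectivity (the C3,C4-syn preference is the least certain element), attack through ring carbon C3 instead of the lateral carbon, and plain reduction of 13 back to 11. The fallback sets out from 11 and 14 and comes back at 16. Lithium pyran-4-olate 12 is made from 11 with LiN(SiMe3)2 in THF at −78 °C as in step 5, aldehyde 14 is added in place of the bromine donor, and the mixture is quenched cold with AcOH after a few minutes. This is the known lateral aldol addition of 2-ethyl-4-pyranone anions to aldehydes. 16 is then separated from its diastereomers by HPLC, accepting lower selectivity and some risk to the aldehyde centre from the basic medium.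

Step 3 (dianion acylation). The risks are competing deprotonation at the tertiary C–H next to the silyloxymethyl group (epimerisation or loss of silanolate) and sluggish acyl transfer from the ester. The fallback sets out from dianion 7 (made from 5 as in step 3) and comes back at 8. Hexanal is added at −78 °C instead of methyl hexanoate, an aldol addition that is faster and cleaner than the acyl substitution, to give (2S)-1-[(tert-butyldimethylsilyl)oxy]-7-hydroxy-2,4,6-trimethyldodecane-3,5-dione F1. F1 is oxidised with Dess–Martin periodinane to 8.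

Step 2 (crossed Claisen on a branched ester). The risks are low conversion and proton transfer to the ester. The fallback sets out from 2 and comes back at 5. Ester 2 is reduced with i-Bu2AlH (CH2Cl2, −78 °C) to (2S)-3-[(tert-butyldimethylsilyl)oxy]-2-methylpropanal F2. Lithium pent-2-en-3-olate 4 is added in THF at −78 °C to give (6S)-7-[(tert-butyldimethylsilyl)oxy]-5-hydroxy-4,6-dimethylheptan-3-one F3 as a diastereomer mixture. F3 is oxidised with Dess–Martin periodinane to 5 (aldol–oxidation in place of the Claisen condensation).

**Further compounds**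
F0 | step 7 | none | none
F1 | step 3 | (2S)-1-[(tert-butyldimethylsilyl)oxy]-7-hydroxy-2,4,6-trimethyldodecane-3,5-dione | CCCCCC(O)C(C)C(=O)C(C)C(=O)[C@@H](C)CO[Si](C)(C)C(C)(C)C
F2 | step 2 | (2S)-3-[(tert-butyldimethylsilyl)oxy]-2-methylpropanal | O=C[C@@H](C)CO[Si](C)(C)C(C)(C)C
F3 | step 2 | (6S)-7-[(tert-butyldimethylsilyl)oxy]-5-hydroxy-4,6-dimethylheptan-3-one | CCC(=O)C(C)C(O)[C@@H](C)CO[Si](C)(C)C(C)(C)C
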